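**Slow substrate.** The slowness of the substrate was what I looked at first: the dusk run still held 65 % of it after 40.0 min, while the warmer summer run held 36 % after 20.0 min. I wanted to know which species leads in two new flasks.

| setting | dusk | summer | south-east | west |
|---|---|---|---|---|
| substrate | 0.067 M | 0.15 M | 0.10 M | 0.10 M |
| gas phase | 18 mM (held) | 18 mM (held) | 18 mM (held) | 18 mM (held) |
| temperature | −3 °C | 12 °C | 8 °C | 0 °C |
| remark | run made earlier | run made earlier |  |  |
| time |  |  | 40 min | 40 min |

| run | time / min | target / % | substrate / % | side product / % |
|---|---|---|---|---|
| dusk | 6.00 | 0 | 98 | 7 |
| dusk | 12.0 | 3 | 89 | 10 |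
| dusk | 20.0 | 3 | 80 | 8 |
| dusk | 25.0 | 5 | 77 | 20 |
| dusk | 30.0 | 7 | 73 | 18 |
| dusk | 40.0 | 7 | 65 | 24 |
| summer | 3.00 | 0 | 87 | 14 |
| summer | 6.00 | 3 | 72 | 27 |
| summer | 12.0 | 3 | 49 | 47 |
| summer | 15.0 | 3 | 41 | 53 |
| summer | 20.0 | 5 | 36 | 62 |

(each reading ± 2 percentage points)

- the earlier runs were read with a standard deviation of 2 percentage points
- at the start none of the gas phase is in solution
- a reading or a percentage of target counts all its forms, free or not
- a reading of substrate is of its free form alone

* which of these there is most of at the end, counted by the substrate in it, south-east (side product / target / substrate)
* which of these there is most of at the end, counted by the substrate in it, west (side product / target / substrate)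
* how much there is at the end of the one of these that leads, in percent of the substrate charged: south-east
* how much there is at the end of the one of these that leads, in percent of the substrate charged: west

**Turning temperature.** I treated the loss of substrate as pseudo-first-order, which gave, as readings from the last points, rate constants of 0.0108 min⁻¹ for dusk and 0.0511 min⁻¹ for summer. Taking the logarithm of the rate constant as straight in temperature between those runs, south-east reached 1.35 and west 0.588. This is the turnover count: time multiplied by the rate constant of substrate loss. The part left is the exponential of minus that count.

**Turning amount.** The two runs differ in charge as well as temperature, so they could not separate the two. By hand I moved nothing for amount, since a first-order loss leaves the percentage unchanged. The gas phase stood at 18 mM in both runs and both new flasks, so I had nothing to read about it.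

**Turning time.** Time multiplies the count directly. The crossing count, where substrate left equals substrate lost, is 0.693. By my reckoning south-east stood above it, with 25.9 % left, and west below it, with 55.5 % left. Target read 7 % in the dusk run and 5 % in the summer run at their last readings, so I took the dusk figure for target in south-east and gave the rest to side product, 67.1 %.

**The forecast.** It said “The substrate decay looks first order within each run”, and named side product at 64 % for south-east and substrate at 55 % for west. My own figures differ from these, 67.1 % against 64 % for south-east and 55.5 % against 55 % for west, but name the same leaders.

**The flasks.** South-east ended with side product at 66.2 %, and its count of 1.35 had given 25.9 % of substrate against 22.5 % found. West ended with substrate at 54.2 %. Changing the dusk run's amount to south-east's kept its substrate at 64.3 %; changing its temperature by itself brought 22.1 %.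

    gas phase ⇌ dissolved gas, rate k1*(csat - [dissolved gas]) (kL = 6.00 × 10⁻⁴ s⁻¹)
    substrate + dissolved gas → target (k = 0.00910 L mol⁻¹ s⁻¹, Ea = 53.0 kJ mol⁻¹)
    substrate → side product (k = 1.80 × 10⁻⁴ s⁻¹, Ea = 85.0 kJ mol⁻¹)
    substrate + target ⇌ idle adduct, settled at all times (K = 20.0 L mol⁻¹, ΔH = −33.0 kJ mol⁻¹)
    2 dissolved gas → self-condensation product (k = 0.0110 L mol⁻¹ s⁻¹, Ea = 45.0 kJ mol⁻¹)
    (constants at 0 °C)

**Colder neighbour.** By my reckoning the lead in south-east passes to substrate once the count falls below the crossing. In a flask like south-east kept at −17 °C, my line carried beyond the runs gives a count of 0.101, so 90.4 % left. That flask held substrate in the lead at 90.6 %, with side product at 3.46 %.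

The numbers in the tables stem from a simulated flask with constants of no real substance.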